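**Retrosynthetic overview**

1. The last operations are desilylation of O5 and an invertive (Mitsunobu) angeloylation of an 8-epi alcohol, so the isomerisation-prone angelate enters only after the carbocycle exists.
2. Key disconnection: the C7–C8 bond of the ten-membered ring. The α-methylene-γ-butyrolactone holds the homoallylic alcohol array C13=C11–C7–C8–O8 (exocyclic C11=C13 on the lactone, ring-fusion carbon C7, carbinol C8). This is the retron of a carbonyl allylation: moving the alkene to C7=C11 gives a 3-(bromomethyl)butenolide, and its CrCl2-mediated intramolecular allylation of a C8 aldehyde closes the carbocycle, sets C7 and C8 and regenerates the exocyclic methylene.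
3. The butenolide comes from ring-closing metathesis of the 2-(bromomethyl)acrylate of the C6 allylic alcohol.
4. The C5/C6 syn-diol comes from a (Z)-γ-alkoxyallylboration of a 2-methylene aldehyde; the (E)-C1=C10 enoate from a Wittig mono-olefination of glutaraldehyde; C15 from an aldehyde α-methylenation.
5. Ring order: lactone ring first (as the butenolide, step 9), ten-membered carbocycle second (step 12).

Key step: step 12

Remark: atoms are numbered as in germacranolides (C1–C10 carbocycle; C11–C13 lactone with C12 the carbonyl and C13 the exocyclic CH2; C14 the ester carbon on C10; C15 the exocyclic CH2 on C4). The Ipc2B reagent from (−)-α-pinene is assumed to add to the Re face of the aldehyde, as its parent allyl reagent does.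

**Step 1**
Reactants: 1 methyl (triphenylphosphoranylidene)acetate; 2 tert-butyl(2-iodoethoxy)dimethylsilane
Product: 4 methyl 4-(tert-butyldimethylsilyloxy)-2-(triphenylphosphoranylidene)butanoate, via phosphonium iodide 3 (not isolated)
Conditions: MeCN, 80 °C; then aq. NaOH, CH2Cl2, 0 °C
Reagents that add atoms: none
Why: C-alkylation of the ester-stabilised ylide by the primary iodide should give the phosphonium salt, which cold aqueous hydroxide deprotonates to the α-substituted stabilised ylide (ylide alkylation).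

**Step 2**
Reactants: 4 methyl 4-(tert-butyldimethylsilyloxy)-2-(triphenylphosphoranylidene)butanoate; 5 glutaraldehyde
Product: 6 methyl (2E)-2-[2-(tert-butyldimethylsilyloxy)ethyl]-7-oxohept-2-enoate
Conditions: 5 (50% aq., 5 equiv), CH2Cl2, rt to 40 °C
Reagents that add atoms: none
Why: Wittig olefination with an α-branched stabilised ylide is reliably (E)-selective (C2 chain trans to CO2Me), and the excess of the symmetrical dialdehyde should hold the reaction at mono-olefination.

**Step 3**
Reactants: 6 methyl (2E)-2-[2-(tert-butyldimethylsilyloxy)ethyl]-7-oxohept-2-enoate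
Product: 7 methyl (2E)-2-[2-(tert-butyldimethylsilyloxy)ethyl]-6-formylhepta-2,6-dienoate
Conditions: 37% aq. CH2O, pyrrolidine (10 mol%), propionic acid (10 mol%), iPrOH, 45 °C
Reagents that add atoms: formaldehyde, C=O
Why: Amine-catalysed Mannich condensation and elimination (aldehyde α-methylenation) should install C15 at the only enolisable α-carbon (C4) without touching the trisubstituted enoate.

**Step 4**
Reactants: 8 allyl alcohol
Product: 9 allyl methoxymethyl ether
Conditions: MOMCl, iPr2NEt, CH2Cl2, 0 °C to rt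
Reagents that add atoms: chloromethyl methyl ether, COCCl
Why: Standard O-alkylation of a primary alcohol with an α-chloro ether (acetal protection).

**Step 5**
Reactants: 9 allyl methoxymethyl ether; 7 methyl (2E)-2-[2-(tert-butyldimethylsilyloxy)ethyl]-6-formylhepta-2,6-dienoate
Product: 12 methyl (2E,7S,8S)-2-[2-(tert-butyldimethylsilyloxy)ethyl]-7-hydroxy-8-(methoxymethoxy)-6-methylidenedeca-2,9-dienoate, via allylborane 10 (not isolated), via borinate 11 (not isolated)
Conditions: 9, sec-BuLi, THF, −78 °C; (+)-Ipc2BOMe; BF3·OEt2; then 7, −78 °C; ethanolamine work-up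
Reagents that add atoms: none
Why: Brown-type alkoxyallylboration through a chair six-membered transition state, in which the (Z)-γ-alkoxyallyl geometry gives the syn C5/C6 diol monoether and the isopinocampheyl groups from (−)-α-pinene direct attack to the Re face of the aldehyde, should set 7S,8S (C5 and C6 of the target); the enoate is inert to the allylborane at −78 °C and the non-oxidative work-up spares it.

**Step 6**
Reactants: 12 methyl (2E,7S,8S)-2-[2-(tert-butyldimethylsilyloxy)ethyl]-7-hydroxy-8-(methoxymethoxy)-6-methylidenedeca-2,9-dienoate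
Product: 13 methyl (2E,7S,8S)-7-(tert-butyldimethylsilyloxy)-2-[2-(tert-butyldimethylsilyloxy)ethyl]-8-(methoxymethoxy)-6-methylidenedeca-2,9-dienoate
Conditions: TBSOTf, 2,6-lutidine, CH2Cl2, −78 to 0 °C
Reagents that add atoms: tert-butyldimethylsilyl triflate, CC(C)(C)[Si](C)(C)OS(=O)(=O)C(F)(F)F
Why: Silyl triflate silylation of the hindered secondary allylic alcohol under buffered conditions, with no stereocentre involved.

**Step 7**
Reactants: 13 methyl (2E,7S,8S)-7-(tert-butyldimethylsilyloxy)-2-[2-(tert-butyldimethylsilyloxy)ethyl]-8-(methoxymethoxy)-6-methylidenedeca-2,9-dienoate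
Product: 15 methyl (2E,7S,8S)-7-(tert-butyldimethylsilyloxy)-2-[2-(tert-butyldimethylsilyloxy)ethyl]-8-hydroxy-6-methylidenedeca-2,9-dienoate, via bipyridinium triflate 14 (not isolated)
Conditions: TMSOTf, 2,2′-bipyridyl, CH2Cl2, 0 °C; then H2O, rt
Reagents that add atoms: none
Why: The acetal centre of the MOM ether is activated by the silyl triflate and captured by 2,2′-bipyridyl as a pyridinium salt that water hydrolyses, whereas the two silyl ethers, which lack an acetal carbon, should survive these buffered, non-protic conditions.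

**Step 8**
Reactants: 15 methyl (2E,7S,8S)-7-(tert-butyldimethylsilyloxy)-2-[2-(tert-butyldimethylsilyloxy)ethyl]-8-hydroxy-6-methylidenedeca-2,9-dienoate; 16 2-(bromomethyl)acrylic acid
Product: 17 methyl (2E,7S,8S)-8-{[2-(bromomethyl)prop-2-enoyl]oxy}-7-(tert-butyldimethylsilyloxy)-2-[2-(tert-butyldimethylsilyloxy)ethyl]-6-methylidenedeca-2,9-dienoate
Conditions: DCC, DMAP (5 mol%), CH2Cl2, −20 to 0 °C
Reagents that add atoms: none
Why: Steglich esterification acylates the only free hydroxyl (O6) with retention at C6, the low temperature and low loading of the nucleophilic catalyst limiting attack on the allylic bromide.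

**Step 9**
Reactants: 17 methyl (2E,7S,8S)-8-{[2-(bromomethyl)prop-2-enoyl]oxy}-7-(tert-butyldimethylsilyloxy)-2-[2-(tert-butyldimethylsilyloxy)ethyl]-6-methylidenedeca-2,9-dienoate
Product: 18 methyl (2E,7S)-7-[(2S)-4-(bromomethyl)-5-oxo-2,5-dihydrofuran-2-yl]-7-(tert-butyldimethylsilyloxy)-2-[2-(tert-butyldimethylsilyloxy)ethyl]-6-methylidenehept-2-enoate
Conditions: second-generation Grubbs catalyst RuCl2(=CHPh)(PCy3)(H2IMes) (5 mol%), CH2Cl2, 40 °C
Reagents that add atoms: none
Why: Ring-closing metathesis between the C7 vinyl group and the acrylate methylene closes the five-membered butenolide with loss of ethylene, which should be strongly favoured over any reaction of the hindered C4=C15 or trisubstituted C1=C10 alkenes and does not touch C6.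

**Step 10**
Reactants: 18 methyl (2E,7S)-7-[(2S)-4-(bromomethyl)-5-oxo-2,5-dihydrofuran-2-yl]-7-(tert-butyldimethylsilyloxy)-2-[2-(tert-butyldimethylsilyloxy)ethyl]-6-methylidenehept-2-enoate
Product: 19 methyl (2E,7S)-7-[(2S)-4-(bromomethyl)-5-oxo-2,5-dihydrofuran-2-yl]-7-(tert-butyldimethylsilyloxy)-2-(2-hydroxyethyl)-6-methylidenehept-2-enoate
Conditions: CSA (cat.), MeOH/CH2Cl2, 0 °C
Reagents that add atoms: none
Why: Acid-catalysed methanolysis cleaves the unhindered primary silyl ether much faster than the hindered secondary one at C5, and the non-basic medium spares the allylic bromide and the epimerisable butenolide γ-centre C6.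

**Step 11**
Reactants: 19 methyl (2E,7S)-7-[(2S)-4-(bromomethyl)-5-oxo-2,5-dihydrofuran-2-yl]-7-(tert-butyldimethylsilyloxy)-2-(2-hydroxyethyl)-6-methylidenehept-2-enoate
Product: 20 methyl (2E,7S)-7-[(2S)-4-(bromomethyl)-5-oxo-2,5-dihydrofuran-2-yl]-7-(tert-butyldimethylsilyloxy)-6-methylidene-2-(2-oxoethyl)hept-2-enoate
Conditions: Dess–Martin periodinane, CH2Cl2, 0 °C; crude aldehyde used at once
Reagents that add atoms: none
Why: Dess–Martin oxidation gives the β,γ-unsaturated aldehyde under neutral, non-enolising conditions, so migration of C1=C10 into conjugation with the aldehyde should be avoided.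

**Step 12**
Reactants: 20 methyl (2E,7S)-7-[(2S)-4-(bromomethyl)-5-oxo-2,5-dihydrofuran-2-yl]-7-(tert-butyldimethylsilyloxy)-6-methylidene-2-(2-oxoethyl)hept-2-enoate
Product: 23 (5S,6S,7R,8S)-5-(tert-butyldimethylsilyloxy)-8-hydroxygermacra-1(10)E,4(15),11(13)-trien-12,6-olid-14-oic acid methyl ester, via allylchromium dichloride 21 (not isolated), via chromium alkoxide 22 (not isolated)
Conditions: CrCl2 (10 equiv), THF, rt, syringe-pump addition of 20 (final 2 mM); then H2O
Reagents that add atoms: none
Why: Divalent chromium reduces the allylic C13–Br bond of the 3-(bromomethyl)butenolide and the resulting allylchromium adds through its γ-carbon C7 to the tethered aldehyde C8 (intramolecular Nozaki–Hiyama–Kishi allylation); the closest known reactions are chromium-mediated ring closures of ω-formyl 2-(bromomethyl)acrylates to medium and large rings and Barbier additions of 3-(bromomethyl)furan-2(5H)-ones to aldehydes. The ten-membered carbocycle closes in a 10-exo-trig mode onto the aldehyde carbonyl, and the SE2′ shift of the double bond from C7=C11 to C11=C13 delivers the α-methylene-γ-butyrolactone in the same event. C7 is controlled by C6: the planar butenolide is attacked on the face opposite its C5 substituent, which is also the only approach that avoids an eclipsed C5–C6–C7–C8 torsion in the forming ring, so the trans-fused lactone (7R) should result. C8 is controlled by the ring-locked allyl geometry: with C6 held trans to CH2Cr and the aldehyde chain equatorial in the chair Zimmerman–Traxler transition state, the 7,8-anti adduct (8S) is expected, which is the configuration that the invertive acylation of step 13 requires. The step needs γ- over α-attack and aldehyde over ester or lactone addition, both inherent to allylchromium reagents, and cyclisation over oligomerisation, which high dilution, the ring-cis C1=C10 enoate and the sp2 centre C4 in the tether should secure.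

**Step 13**
Reactants: 23 (5S,6S,7R,8S)-5-(tert-butyldimethylsilyloxy)-8-hydroxygermacra-1(10)E,4(15),11(13)-trien-12,6-olid-14-oic acid methyl ester; 24 angelic acid
Product: 25 (5S,6S,7R,8R)-8-angeloyloxy-5-(tert-butyldimethylsilyloxy)germacra-1(10)E,4(15),11(13)-trien-12,6-olid-14-oic acid methyl ester
Conditions: PPh3, DIAD (betaine pre-formed), 24, toluene, 0 °C to rt
Reagents that add atoms: none
Why: Mitsunobu esterification displaces the C8 oxyphosphonium by angelate with inversion (8S to 8R), and because the acid acts only as a carboxylate nucleophile its (Z)-alkene is never acyl-activated and should not isomerise to the tiglate.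

**Step 14**
Reactants: 25 (5S,6S,7R,8R)-8-angeloyloxy-5-(tert-butyldimethylsilyloxy)germacra-1(10)E,4(15),11(13)-trien-12,6-olid-14-oic acid methyl ester
Product: 26 (5S,6S,7R,8R)-8-angeloyloxy-5-hydroxygermacra-1(10)E,4(15),11(13)-trien-12,6-olid-14-oic acid methyl ester (CNP0163095.1)
Conditions: HF·pyridine, pyridine, THF, 0 °C to rt
Reagents that add atoms: none
Why: Acidic fluoride desilylation should free O5 while leaving the angelate, the methyl ester and the α-methylene lactone untouched, which basic fluoride sources might not.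

**Compound list**

1 | methyl (triphenylphosphoranylidene)acetate | COC(=O)C=P(c1ccccc1)(c1ccccc1)c1ccccc1 | starting material
2 | tert-butyl(2-iodoethoxy)dimethylsilane | CC(C)(C)[Si](C)(C)OCCI | starting material
3 | [4-(tert-butyldimethylsilyloxy)-1-methoxy-1-oxobutan-2-yl]triphenylphosphonium iodide | COC(=O)C(CCO[Si](C)(C)C(C)(C)C)[P+](c1ccccc1)(c1ccccc1)c1ccccc1.[I-] | intermediate
4 | methyl 4-(tert-butyldimethylsilyloxy)-2-(triphenylphosphoranylidene)butanoate | COC(=O)C(CCO[Si](C)(C)C(C)(C)C)=P(c1ccccc1)(c1ccccc1)c1ccccc1 | intermediate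
5 | glutaraldehyde (pentanedial) | O=CCCCC=O | starting material
6 | methyl (2E)-2-[2-(tert-butyldimethylsilyloxy)ethyl]-7-oxohept-2-enoate | CC(C)(C)[Si](C)(C)OCC/C(C(=O)OC)=C\CCCC=O | intermediate
7 | methyl (2E)-2-[2-(tert-butyldimethylsilyloxy)ethyl]-6-formylhepta-2,6-dienoate | CC(C)(C)[Si](C)(C)OCC/C(C(=O)OC)=C\CCC(=C)C=O | intermediate
8 | allyl alcohol | C=CCO | starting material
9 | allyl methoxymethyl ether | C=CCOCOC | intermediate
10 | [(2Z)-3-(methoxymethoxy)prop-2-en-1-yl]diisopinocampheylborane, Ipc groups from (−)-α-pinene | COCO/C=C\CB([C@H]1C[C@H]2C[C@@H]([C@@H]1C)C2(C)C)[C@H]1C[C@H]2C[C@@H]([C@@H]1C)C2(C)C | intermediate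
11 | O7-diisopinocampheylboryl borinate of 12 | C=C[C@H](OCOC)[C@@H](OB([C@H]1C[C@H]2C[C@@H]([C@@H]1C)C2(C)C)[C@H]1C[C@H]2C[C@@H]([C@@H]1C)C2(C)C)C(=C)CC/C=C(\CCO[Si](C)(C)C(C)(C)C)C(=O)OC | intermediate
12 | methyl (2E,7S,8S)-2-[2-(tert-butyldimethylsilyloxy)ethyl]-7-hydroxy-8-(methoxymethoxy)-6-methylidenedeca-2,9-dienoate | C=C[C@H](OCOC)[C@@H](O)C(=C)CC/C=C(\CCO[Si](C)(C)C(C)(C)C)C(=O)OC | intermediate
13 | methyl (2E,7S,8S)-7-(tert-butyldimethylsilyloxy)-2-[2-(tert-butyldimethylsilyloxy)ethyl]-8-(methoxymethoxy)-6-methylidenedeca-2,9-dienoate | C=C[C@H](OCOC)[C@@H](O[Si](C)(C)C(C)(C)C)C(=C)CC/C=C(\CCO[Si](C)(C)C(C)(C)C)C(=O)OC | intermediate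
14 | 1-(alkoxymethyl)-2,2′-bipyridinium triflate derived from 13 (OMe of the acetal replaced by the bipyridinium nitrogen) | C=C[C@H](OC[n+]1ccccc1-c1ccccn1)[C@@H](O[Si](C)(C)C(C)(C)C)C(=C)CC/C=C(\CCO[Si](C)(C)C(C)(C)C)C(=O)OC.[O-]S(=O)(=O)C(F)(F)F | intermediate
15 | methyl (2E,7S,8S)-7-(tert-butyldimethylsilyloxy)-2-[2-(tert-butyldimethylsilyloxy)ethyl]-8-hydroxy-6-methylidenedeca-2,9-dienoate | C=C[C@H](O)[C@@H](O[Si](C)(C)C(C)(C)C)C(=C)CC/C=C(\CCO[Si](C)(C)C(C)(C)C)C(=O)OC | intermediate
16 | 2-(bromomethyl)acrylic acid | C=C(CBr)C(=O)O | starting material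
17 | methyl (2E,7S,8S)-8-{[2-(bromomethyl)prop-2-enoyl]oxy}-7-(tert-butyldimethylsilyloxy)-2-[2-(tert-butyldimethylsilyloxy)ethyl]-6-methylidenedeca-2,9-dienoate | C=C[C@H](OC(=O)C(=C)CBr)[C@@H](O[Si](C)(C)C(C)(C)C)C(=C)CC/C=C(\CCO[Si](C)(C)C(C)(C)C)C(=O)OC | intermediate
18 | methyl (2E,7S)-7-[(2S)-4-(bromomethyl)-5-oxo-2,5-dihydrofuran-2-yl]-7-(tert-butyldimethylsilyloxy)-2-[2-(tert-butyldimethylsilyloxy)ethyl]-6-methylidenehept-2-enoate | BrCC1=C[C@H](OC1=O)[C@@H](O[Si](C)(C)C(C)(C)C)C(=C)CC/C=C(\CCO[Si](C)(C)C(C)(C)C)C(=O)OC | intermediate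
19 | methyl (2E,7S)-7-[(2S)-4-(bromomethyl)-5-oxo-2,5-dihydrofuran-2-yl]-7-(tert-butyldimethylsilyloxy)-2-(2-hydroxyethyl)-6-methylidenehept-2-enoate | BrCC1=C[C@H](OC1=O)[C@@H](O[Si](C)(C)C(C)(C)C)C(=C)CC/C=C(\CCO)C(=O)OC | intermediate
20 | methyl (2E,7S)-7-[(2S)-4-(bromomethyl)-5-oxo-2,5-dihydrofuran-2-yl]-7-(tert-butyldimethylsilyloxy)-6-methylidene-2-(2-oxoethyl)hept-2-enoate | BrCC1=C[C@H](OC1=O)[C@@H](O[Si](C)(C)C(C)(C)C)C(=C)CC/C=C(\CC=O)C(=O)OC | intermediate
21 | allylchromium dichloride from 20 (CrCl2 on C13 in place of Br) | Cl[Cr](Cl)CC1=C[C@H](OC1=O)[C@@H](O[Si](C)(C)C(C)(C)C)C(=C)CC/C=C(\CC=O)C(=O)OC | intermediate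
22 | O8-dichlorochromium alkoxide of 23 | C=C1C(=O)O[C@H]2[C@H]1[C@@H](O[Cr](Cl)Cl)C/C(C(=O)OC)=C\CCC(=C)[C@@H]2O[Si](C)(C)C(C)(C)C | intermediate
23 | (5S,6S,7R,8S)-5-(tert-butyldimethylsilyloxy)-8-hydroxygermacra-1(10)E,4(15),11(13)-trien-12,6-olid-14-oic acid methyl ester (trans-fused lactone, 8-epi alcohol) | C=C1C(=O)O[C@H]2[C@H]1[C@@H](O)C/C(C(=O)OC)=C\CCC(=C)[C@@H]2O[Si](C)(C)C(C)(C)C | intermediate
24 | angelic acid, (2Z)-2-methylbut-2-enoic acid | C/C=C(/C)C(=O)O | starting material
25 | (5S,6S,7R,8R)-8-angeloyloxy-5-(tert-butyldimethylsilyloxy)germacra-1(10)E,4(15),11(13)-trien-12,6-olid-14-oic acid methyl ester | C=C1C(=O)O[C@H]2[C@H]1[C@H](OC(=O)/C(C)=C\C)C/C(C(=O)OC)=C\CCC(=C)[C@@H]2O[Si](C)(C)C(C)(C)C | intermediate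
26 | (5S,6S,7R,8R)-8-angeloyloxy-5-hydroxygermacra-1(10)E,4(15),11(13)-trien-12,6-olid-14-oic acid methyl ester (CNP0163095.1) | C=C1C(=O)O[C@H]2[C@H]1[C@H](OC(=O)/C(C)=C\C)C/C(C(=O)OC)=C\CCC(=C)[C@@H]2O | target

**Step count and risks**

Total steps: 14. Longest linear sequence: 13 (steps 1–3 and 5–14); step 4 is a one-step side branch.

Step 12 (ring closure). The allylchromium may be consumed by oligomerisation or protonation before the strained ten-membered ring closes, or the aldehyde face may not be differentiated as the chair model predicts. The fallback sets out from 19 and replaces the closed chromium transition state by a Lewis-acid-promoted open one. Barbier-type stannylation of 19 (Bu3SnCl, Zn, THF/aq. NH4Cl) should give the allylstannane F1, and Dess–Martin oxidation the stannyl aldehyde F2. BF3·OEt2 in CH2Cl2 at −78 °C under high dilution (intramolecular Hosomi–Sakurai-type allylstannane addition) should then close the ring through an open transition state, which favours the 7,8-syn adduct, the 8R alcohol F3. Acylation of F3 with the mixed anhydride of 24 and 2,4,6-trichlorobenzoyl chloride (Et3N, toluene; Yamaguchi conditions, retention at C8) returns to the route at 25.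

Step 13 (Mitsunobu). The activated C8 oxygen may be lost by elimination toward C9, giving a diene conjugated with the C14 ester, or substitution at the hindered carbinol may not occur. The fallback sets out from 23 and inverts C8 by oxidation and reduction instead of displacement. Dess–Martin oxidation should give the C8 ketone F4. Luche reduction (NaBH4, CeCl3, MeOH, −78 °C), with hydride approaching the carbonyl face remote from the fused lactone, should give the 8R alcohol F3. Yamaguchi acylation with 24, as above, returns to the route at 25.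

Step 9 (butenolide formation). The allylic bromide may deactivate the ruthenium carbene or the closure onto the α-substituted acrylate may stall; the same bromide may also be attacked by the acylation catalyst in step 8. The fallback sets out from 15 and carries C13 as a protected alcohol. Commercial ethyl 2-(hydroxymethyl)acrylate is etherified with 4-methoxybenzyl trichloroacetimidate (cat. CSA) to the ether ester F5 and saponified (LiOH) to the acid F6. Steglich esterification of 15 with F6 gives the ester F7, and ring-closing metathesis with the same second-generation Grubbs catalyst gives the butenolide F8. DDQ (CH2Cl2/H2O) frees the allylic alcohol F9, and Appel bromination (CBr4, PPh3) returns to the route at 18.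

**Further compounds**

F1 | step 12 | methyl (2E,7S)-7-(tert-butyldimethylsilyloxy)-2-(2-hydroxyethyl)-6-methylidene-7-{(2S)-5-oxo-4-[(tributylstannyl)methyl]-2,5-dihydrofuran-2-yl}hept-2-enoate | CCCC[Sn](CCCC)(CCCC)CC1=C[C@H](OC1=O)[C@@H](O[Si](C)(C)C(C)(C)C)C(=C)CC/C=C(\CCO)C(=O)OC
F2 | step 12 | methyl (2E,7S)-7-(tert-butyldimethylsilyloxy)-6-methylidene-2-(2-oxoethyl)-7-{(2S)-5-oxo-4-[(tributylstannyl)methyl]-2,5-dihydrofuran-2-yl}hept-2-enoate | CCCC[Sn](CCCC)(CCCC)CC1=C[C@H](OC1=O)[C@@H](O[Si](C)(C)C(C)(C)C)C(=C)CC/C=C(\CC=O)C(=O)OC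
F3 | step 12 | (5S,6S,7R,8R)-5-(tert-butyldimethylsilyloxy)-8-hydroxygermacra-1(10)E,4(15),11(13)-trien-12,6-olid-14-oic acid methyl ester | C=C1C(=O)O[C@H]2[C@H]1[C@H](O)C/C(C(=O)OC)=C\CCC(=C)[C@@H]2O[Si](C)(C)C(C)(C)C
F4 | step 13 | (5S,6S,7S)-5-(tert-butyldimethylsilyloxy)-8-oxogermacra-1(10)E,4(15),11(13)-trien-12,6-olid-14-oic acid methyl ester | C=C1C(=O)O[C@H]2[C@H]1C(=O)C/C(C(=O)OC)=C\CCC(=C)[C@@H]2O[Si](C)(C)C(C)(C)C
F5 | step 9 | ethyl 2-{[(4-methoxybenzyl)oxy]methyl}acrylate | C=C(COCc1ccc(OC)cc1)C(=O)OCC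
F6 | step 9 | 2-{[(4-methoxybenzyl)oxy]methyl}acrylic acid | C=C(COCc1ccc(OC)cc1)C(=O)O
F7 | step 9 | methyl (2E,7S,8S)-7-(tert-butyldimethylsilyloxy)-2-[2-(tert-butyldimethylsilyloxy)ethyl]-8-[(2-{[(4-methoxybenzyl)oxy]methyl}prop-2-enoyl)oxy]-6-methylidenedeca-2,9-dienoate | C=C[C@H](OC(=O)C(=C)COCc1ccc(OC)cc1)[C@@H](O[Si](C)(C)C(C)(C)C)C(=C)CC/C=C(\CCO[Si](C)(C)C(C)(C)C)C(=O)OC
F8 | step 9 | methyl (2E,7S)-7-(tert-butyldimethylsilyloxy)-2-[2-(tert-butyldimethylsilyloxy)ethyl]-7-[(2S)-4-{[(4-methoxybenzyl)oxy]methyl}-5-oxo-2,5-dihydrofuran-2-yl]-6-methylidenehept-2-enoate | COc1ccc(COCC2=C[C@H](OC2=O)[C@@H](O[Si](C)(C)C(C)(C)C)C(=C)CC/C=C(\CCO[Si](C)(C)C(C)(C)C)C(=O)OC)cc1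
F9 | step 9 | methyl (2E,7S)-7-(tert-butyldimethylsilyloxy)-2-[2-(tert-butyldimethylsilyloxy)ethyl]-7-[(2S)-4-(hydroxymethyl)-5-oxo-2,5-dihydrofuran-2-yl]-6-methylidenehept-2-enoate | OCC1=C[C@H](OC1=O)[C@@H](O[Si](C)(C)C(C)(C)C)C(=C)CC/C=C(\CCO[Si](C)(C)C(C)(C)C)C(=O)OC
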